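## Analysis of the target

The target (31) is a dimeric isoflavan. An upper 7-hydroxychroman (O1, C2, C3, C4, C4a–C8a; its benzo ring is ring A) carries the 2,3-dihydroxy-4-methoxyphenyl ring B' at C3 and a benzene ring D at C4 (Ca bonded to C4, Cb–OMe, Cd–OH, Cf substituted). Ring D is at the same time the 3-aryl group of a lower 7-hydroxychroman (O1'', C2'', C3'', C4'', benzo ring A''), bonded through Cf–C3''. There are three stereocentres: C3 (R) and C4 (S) are adjacent and hold their aryl groups trans, while C3'' (R) is too far from C4 to be controlled by it and needs its own source of absolute configuration. Five phenols must be released at the end, one pair forming the easily oxidised catechol of ring B', while two aryl methyl ethers must stay; this fixes benzyl as the only protecting group. Rings D and A'' are resorcinol-type and strongly nucleophilic, so strong acids and strong electrophiles are excluded once they are present. The hard part is C4, a diarylmethine whose ring D neighbour is blocked at both ortho positions (OMe at Cb, the lower chroman at Cf), next to a second benzylic centre C3 that epimerises whenever C2 is a carbonyl. The plan rests on the position of O1 between the aryl carbon C8a and C2: without O1 the pyran ring is an indane in which C2 is a ketone bonded to C8a, C3 is the α-methylene and C4 is C3 of a 1-indanone.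

## Retrosynthetic reasoning

**31 from pentabenzyl ether 30.** The five O–benzyl bonds are cut last, in one hydrogenolysis. No earlier step then meets a free catechol or free resorcinol, and the two methyl ethers are never at risk.

**30 from diol 29.** The O1–C2 bond is cut. Closing it by substitution at a primary carbon with the ring A phenol touches neither C3 nor C4. Ionic reduction of lactol 28 was set aside: a cation at C2 would sit next to the new C3 centre and within reach of the 2'-benzyloxy oxygen of ring B'.

**29 from lactol 20 and iodonium salt 27.** The C3–C1' bond is cut. At the aldehyde level C3 is an enamine nucleophile, and ring B' can come as an electrophilic aryl donor whose substitution pattern is fixed by where the iodine sits. The forward step must place ring B' trans to ring D and reduce the aldehyde in the same flask, so that the α-aryl centre cannot drift.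

**20 from lactone 19.** This is only a change of oxidation level at C2.

**19 from indanone 18 (the key disconnection).** O1 is taken out, which cuts O1–C8a and O1–C2 and contracts the lactone to a five-membered ketone. Ring A then needs no ortho oxygen when it is joined to C4. C4 can be set on a carbocycle. C3 remains a plain methylene, which the forward oxygen insertion needs so that the aryl carbon, not C3, migrates.

**18 from chalcone 17.** The C4–C4a bond is cut (C3–C3a of the indanone). The bromine in 17 marks the ring A carbon that closes onto the enone β-carbon, so the site of ring closure is not left to arene reactivity. A Friedel–Crafts acylation was considered and set aside: the carbon to be acylated is meta to the ring A alkoxy group, rings D and A'' offer far better nucleophilic positions, and benzyl ethers do not survive the acids needed. The forward step must set C4 under control of a chiral palladium catalyst.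

**17 from aldehyde 14 and ketone 16.** The enone double bond is cut by a retro-aldol condensation. This joins the complete ring D/lower chroman unit to ring A in one step.

**14 from alcohol 13 and diol 12.** The O1''–C8a'' aryl ether bond is cut, to a primary alcohol and an aryl bromide. The forward ring closure is an intramolecular palladium-catalysed etherification, which needs no activation of either hydroxyl group of 12, followed by oxidation of the benzylic alcohol.

**12 from imide 11, and 11 from imide 10 and benzyl bromide 4.** The C3''–C4'' bond is cut. An auxiliary-controlled enolate alkylation sets the remote C3'' centre early and reliably, and hydride then removes the auxiliary and lowers the ring D ester in one operation.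

**10 from acid 8, toluate 7, phenol 6 and methyl orsellinate 5.** C2'' is traced to a carboxyl group put on the ortho-methyl group of 7. Compound 5 already holds the ring D pattern: the ester carbon becomes C4, and the two hydroxyl groups are told apart by the hydrogen bond of one of them to the ester.

**Side fragments.** Bromide 4 comes from aldehyde 1 through 2 and 3. Ketone 16 comes from ketone 15 by bromination para to the ether. Salt 27 comes from iodide 25, which goes back through 23 and 22 to 3-methoxycatechol 21. Masking the catechol as the diacetate leaves the methoxy group as the only strong director, so iodine enters para to it.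

## Alternatives that were turned down

**Alternative 1:** The lower half is cut at Cf–C3'' and C4''–C4a''. In the forward step bromide A2 (the finished upper chroman with bromine at Cf) is lithiated and added to vinylboronic ester A3. The boron ate complex then meets aryl triflate A4 under Pd(OAc)2 and a Mandyphos ligand; ring D shifts from boron to carbon and reductive elimination gives the secondary boronic ester A1.
- For it: it is convergent, ring A'' arrives late, and C3'' is set by a catalyst, not by a stoichiometric auxiliary. On these points it is stronger than the chosen route.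
- Against it: the migrating aryl group has the whole upper chroman on the carbon next to Cf, so both ate-complex formation and the 1,2-shift are hindered. The electron-rich ortho-alkoxy triflate A4 adds slowly to zerovalent palladium. Catalyst control must work against two existing stereocentres.
- After A1 a one-carbon homologation at boron, oxidation, acetal removal and ring closure are still needed before hydrogenolysis. The upper C3/C4 pair is not addressed at all and needs a second strategy.
- The chosen route sets C3'' at the start by a dependable alkylation and keeps organolithium chemistry away from late intermediates.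

**Alternative 2:** Ring D itself is taken apart, at Ca–Cb, Cc–Cd and Cd–Ce. In the forward step diazo enone A6, which joins both chromans, undergoes Wolff rearrangement. The ketene adds methoxyacetylene A7, and cyclobutenone opening and 6π closure give phenol A5.
- For it: the ring D substitution pattern is built with fixed regiochemistry, and A5 is one hydrogenolysis from the target. The endgame is shorter than in the chosen route.
- Against it: A6 must already contain all three stereocentres in two separately made chroman fragments, so the overall count is higher. The diazo carbon bears a secondary alkyl group with a β-hydrogen, which invites a 1,2-hydrogen shift of the carbene. The ketene carries two bulky branches at the carbons that must become Ca and Cf, which hinders both the cycloaddition and the electrocyclisation. A7 is volatile and unstable.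
- The chosen route takes the ring D pattern ready-made from 5, so the main asset of the benzannulation is not needed.

**Alternative 3:** The upper pyran ring is cut at C3–C4 and O1–C2. In the forward step the ortho-quinone methide released from carbinol A9 is trapped by the enamine formed from arylacetaldehyde A10 and a prolinol-derived amine catalyst, giving lactol A8.
- For it: A8 is the same compound as lactol 28 of the chosen route, reached in one bond-forming step from three aryl pieces, with the ring A oxygen present from the start. On step economy and convergence this alternative is clearly stronger.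
- Against it: the electrophilic carbon of the quinone methide carries ring D with both ortho positions occupied, so the aryl group is twisted and the carbon is shielded. The alkoxy groups stabilise the quinone methide and make it less reactive. A10 self-condenses readily. C4 would be set by the approach geometry to a quinone methide of uncertain alkene geometry, with the remote C3'' centre adding further diastereomers.
- The chosen route separates the two events: C4 is set in an intramolecular palladium step and C3 in a later enamine arylation with thermodynamic backing. Each is on a substrate class where the reaction type is established.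

Key step: step 15

Assumption: the sense of induction of the imidazolidinone in step 21 is taken from the accepted facial models; if a first run shows the opposite sense, the antipode is used and nothing else changes. The enantiomer of the chiral bisphosphine that delivers 18 in step 14 is fixed in a first run.

Abbreviations used in names: ArD = 4-(benzyloxy)-2-[(3R)-7-(benzyloxy)-3,4-dihydro-2H-chromen-3-yl]-6-methoxyphenyl; ArB = 2,3-bis(benzyloxy)-4-methoxyphenyl.

## Route

Step 1
Reactants: 1 2-bromo-4-hydroxybenzaldehyde
Product: 2 4-(benzyloxy)-2-bromobenzaldehyde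
Conditions: BnBr, K2CO3, DMF, rt
Reagents that add atoms: benzyl bromide BrCc1ccccc1
Why: Williamson ether synthesis on the phenoxide; the aldehyde and the aryl bromide are inert.

Step 2
Reactants: 2 4-(benzyloxy)-2-bromobenzaldehyde
Product: 3 [4-(benzyloxy)-2-bromophenyl]methanol
Conditions: NaBH4, MeOH/THF, 0 °C
Reagents that add atoms: none
Why: Borohydride reduction of an aldehyde; the aryl bromide and the benzyl ether are not affected.

Step 3
Reactants: 3 [4-(benzyloxy)-2-bromophenyl]methanol
Product: 4 4-(benzyloxy)-2-bromo-1-(bromomethyl)benzene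
Conditions: PBr3, CH2Cl2, 0 °C
Reagents that add atoms: phosphorus tribromide BrP(Br)Br
Why: Substitution of the benzylic alcohol through its bromophosphite; with only one alkoxy group on the ring the bromide is stable enough to handle, unlike 2,4-dialkoxybenzyl bromides.

Step 4
Reactants: 5 methyl 2,4-dihydroxy-6-methylbenzoate (methyl orsellinate)
Product: 6 methyl 4-(benzyloxy)-2-hydroxy-6-methylbenzoate
Conditions: BnBr (1.05 equiv), K2CO3, acetone, reflux
Reagents that add atoms: benzyl bromide BrCc1ccccc1
Why: Williamson ether synthesis; the 2-hydroxyl is held in a hydrogen bond to the ester carbonyl, so the 4-hydroxyl is alkylated selectively.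

Step 5
Reactants: 6 methyl 4-(benzyloxy)-2-hydroxy-6-methylbenzoate
Product: 7 methyl 4-(benzyloxy)-2-methoxy-6-methylbenzoate
Conditions: MeI, K2CO3, DMF, 50 °C
Reagents that add atoms: iodomethane CI
Why: Williamson methylation of the hydrogen-bonded phenol under more forcing conditions; this fixes OMe at Cb and OBn at Cd of ring D.

Step 6
Reactants: 7 methyl 4-(benzyloxy)-2-methoxy-6-methylbenzoate
Product: 8 [5-(benzyloxy)-3-methoxy-2-(methoxycarbonyl)phenyl]acetic acid
Conditions: LiN(i-Pr)2 (2.2 equiv), THF, −78 °C; CO2; aq HCl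
Reagents that add atoms: carbon dioxide O=C=O
Why: Lateral lithiation of an ortho-toluate followed by carboxylation; the ester acidifies the ortho-methyl group and, flanked on both sides, resists attack by the benzylic anion at −78 °C.

Step 7
Reactants: 8 [5-(benzyloxy)-3-methoxy-2-(methoxycarbonyl)phenyl]acetic acid
Product: 10 methyl 4-(benzyloxy)-2-{2-[(4R)-4-benzyl-2-oxo-1,3-oxazolidin-3-yl]-2-oxoethyl}-6-methoxybenzoate, via mixed pivalic anhydride 9 (not isolated)
Conditions: t-BuCOCl, Et3N, THF, −20 °C; then (R)-4-benzyl-2-oxazolidinone, LiCl, −20 °C → rt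
Reagents that add atoms: (R)-4-benzyl-2-oxazolidinone O=C1N[C@H](Cc2ccccc2)CO1; pivaloyl chloride CC(C)(C)C(=O)Cl (its atoms remain only in 9)
Why: N-Acylation of the oxazolidinone through the mixed anhydride, which is attacked at the less hindered arylacetyl carbonyl; the hindered aryl ester does not react.

Step 8
Reactants: 10 methyl 4-(benzyloxy)-2-{2-[(4R)-4-benzyl-2-oxo-1,3-oxazolidin-3-yl]-2-oxoethyl}-6-methoxybenzoate; 4 4-(benzyloxy)-2-bromo-1-(bromomethyl)benzene
Product: 11 methyl 4-(benzyloxy)-2-{(2R)-1-[(4R)-4-benzyl-2-oxo-1,3-oxazolidin-3-yl]-3-[4-(benzyloxy)-2-bromophenyl]-1-oxopropan-2-yl}-6-methoxybenzoate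
Conditions: NaN(SiMe3)2, THF, −78 °C; then 4, −78 → −30 °C
Reagents that add atoms: none
Why: Evans asymmetric alkylation; the sodium-chelated Z-enolate is attacked by 4 on the face away from the benzyl group of the (R)-auxiliary, which gives the (R) configuration at the new centre, the future C3''.

Step 9
Reactants: 11 methyl 4-(benzyloxy)-2-{(2R)-1-[(4R)-4-benzyl-2-oxo-1,3-oxazolidin-3-yl]-3-[4-(benzyloxy)-2-bromophenyl]-1-oxopropan-2-yl}-6-methoxybenzoate
Product: 12 (2R)-3-[4-(benzyloxy)-2-bromophenyl]-2-[5-(benzyloxy)-2-(hydroxymethyl)-3-methoxyphenyl]propan-1-ol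
Conditions: LiAlH4, THF, 0 °C
Reagents that add atoms: none
Why: Hydride reduction removes the auxiliary as the primary alcohol and reduces the hindered benzoate to the benzylic alcohol in one operation; the aryl bromide survives at 0 °C and the stereocentre is no longer α to a carbonyl.

Step 10
Reactants: 12 (2R)-3-[4-(benzyloxy)-2-bromophenyl]-2-[5-(benzyloxy)-2-(hydroxymethyl)-3-methoxyphenyl]propan-1-ol
Product: 13 {4-(benzyloxy)-2-[(3R)-7-(benzyloxy)-3,4-dihydro-2H-chromen-3-yl]-6-methoxyphenyl}methanol
Conditions: Pd(OAc)2 (5 mol %), 2-(di-tert-butylphosphino)-1,1'-binaphthyl (6 mol %), Cs2CO3, toluene, 60 °C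
Reagents that add atoms: none
Why: Intramolecular palladium-catalysed aryl ether formation (Buchwald etherification), the known ring closure of isoflavans; the aliphatic hydroxyl reaches palladium through a seven-membered palladacycle, whereas the hindered benzylic hydroxyl would need a nine-membered one.

Step 11
Reactants: 13 {4-(benzyloxy)-2-[(3R)-7-(benzyloxy)-3,4-dihydro-2H-chromen-3-yl]-6-methoxyphenyl}methanol
Product: 14 4-(benzyloxy)-2-[(3R)-7-(benzyloxy)-3,4-dihydro-2H-chromen-3-yl]-6-methoxybenzaldehyde
Conditions: MnO2, CH2Cl2, rt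
Reagents that add atoms: none
Why: Selective oxidation of an electron-rich benzylic alcohol to the aldehyde, which stops at that level.

Step 12
Reactants: 15 1-[3-(benzyloxy)phenyl]ethan-1-one
Product: 16 1-[5-(benzyloxy)-2-bromophenyl]ethan-1-one
Conditions: N-bromosuccinimide, MeCN, rt, dark
Reagents that add atoms: N-bromosuccinimide O=C1CCC(=O)N1Br
Why: Electrophilic aromatic bromination para to the ether oxygen, the most activated and least hindered position; without acid or radical initiator the methyl ketone is not brominated.

Step 13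
Reactants: 14 4-(benzyloxy)-2-[(3R)-7-(benzyloxy)-3,4-dihydro-2H-chromen-3-yl]-6-methoxybenzaldehyde; 16 1-[5-(benzyloxy)-2-bromophenyl]ethan-1-one
Product: 17 (2E)-3-(ArD)-1-[5-(benzyloxy)-2-bromophenyl]prop-2-en-1-one
Conditions: KOH, EtOH/THF, rt
Reagents that add atoms: none
Why: Claisen–Schmidt condensation; 14 cannot enolise, the aldol dehydrates by E1cB to the (E)-enone, and C3'' has no acidic hydrogen.

Step 14
Reactants: 17 (2E)-3-(ArD)-1-[5-(benzyloxy)-2-bromophenyl]prop-2-en-1-one
Product: 18 (3S)-6-(benzyloxy)-3-(ArD)-2,3-dihydro-1H-inden-1-one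
Conditions: Pd(OAc)2 (5 mol %), 3,5-Xyl-MeO-BIPHEP (6 mol %, enantiomer that gives the 3S ketone), i-Pr2NEt, PhCO2H, ethylene glycol, 90 °C
Reagents that add atoms: none
Why: Asymmetric intramolecular reductive Heck cyclisation of a 2'-bromochalcone, a known route to 3-aryl-1-indanones: zerovalent palladium inserts into C–Br, the aryl group adds to the enone β-carbon within the chiral bisphosphine pocket, and the palladium enolate is protonated while the amine returns divalent palladium to the zerovalent state. The ligand sets the new centre (S); the position of bromine, not arene nucleophilicity, decides which carbon closes the ring.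

Step 15
Reactants: 18 (3S)-6-(benzyloxy)-3-(ArD)-2,3-dihydro-1H-inden-1-one
Product: 19 (4S)-7-(benzyloxy)-4-(ArD)-3,4-dihydro-2H-chromen-2-one
Conditions: mCPBA (3 equiv), NaHCO3, CH2Cl2, 0 °C → rt, dark
Reagents that add atoms: 3-chloroperbenzoic acid O=C(OO)c1cccc(Cl)c1
Why: Baeyer–Villiger oxidation of a 1-indanone, the known conversion of 1-indanones into 3,4-dihydrocoumarins. The peracid adds to the C1 carbonyl to give the Criegee adduct, and the group anti to the breaking O–O bond shifts to oxygen as the carboxylate leaves. Two groups could shift, the aryl carbon C7a and the primary C2 methylene; the aryl carbon stabilises the electron-poor transition state far better, so oxygen enters between C7a and C1. The six-membered lactone is therefore closed by ring expansion of the five-membered ketone through a 1,2-shift from carbon to oxygen, and the two new bonds are O1–C8a and O1–C2 in chroman numbering. No stereocentre is formed, and the existing one (C3 of 18, C4 of 19) is β to the carbonyl, is not enolisable and keeps its (S) configuration. The step needs regioselectivity (aryl over methylene shift) and chemoselectivity (ketone over the dialkoxyarenes); the first is secured by C2 being an unbranched CH2, which is why ring B' is not yet attached, and the second by the mild hydrogencarbonate-buffered peracid, which keeps arene hydroxylation slow and the aryl lactone closed. The 6-benzyloxy group is meta to the migrating carbon and should slow the shift only slightly.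

Step 16
Reactants: 19 (4S)-7-(benzyloxy)-4-(ArD)-3,4-dihydro-2H-chromen-2-one
Product: 20 (4S)-7-(benzyloxy)-4-(ArD)-3,4-dihydro-2H-chromen-2-ol (both C2 epimers)
Conditions: i-Bu2AlH (1.1 equiv), CH2Cl2, −78 °C
Reagents that add atoms: none
Why: Partial reduction of a lactone to the lactol; the aluminium hemiacetal is stable at −78 °C and collapses only on work-up, and C4 is not involved.

Step 17
Reactants: 21 3-methoxybenzene-1,2-diol (3-methoxycatechol)
Product: 22 3-methoxy-1,2-phenylene diacetate
Conditions: Ac2O, pyridine, DMAP (cat.), CH2Cl2, rt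
Reagents that add atoms: acetic anhydride CC(=O)OC(C)=O
Why: Acetylation of both phenols; this turns the two strongest directors into weak ones and protects the catechol from oxidation.

Step 18
Reactants: 22 3-methoxy-1,2-phenylene diacetate
Product: 23 3-iodo-6-methoxy-1,2-phenylene diacetate
Conditions: N-iodosuccinimide, CF3CO2H, MeCN, rt
Reagents that add atoms: N-iodosuccinimide O=C1CCC(=O)N1I
Why: Electrophilic aromatic iodination; the methoxy group is the only strong donor left and directs iodine to its para position, the carbon that becomes C1' of ring B'.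

Step 19
Reactants: 23 3-iodo-6-methoxy-1,2-phenylene diacetate
Product: 25 2,3-bis(benzyloxy)-1-iodo-4-methoxybenzene, via 3-iodo-6-methoxybenzene-1,2-diol 24 (not isolated)
Conditions: K2CO3, MeOH, Ar, rt; evaporate; BnBr, K2CO3, DMF, rt
Reagents that add atoms: benzyl bromide BrCc1ccccc1
Why: Methanolysis of the aryl acetates and Williamson benzylation in one flask under argon, so that the air-sensitive iodocatechol is never handled.

Step 20
Reactants: 25 2,3-bis(benzyloxy)-1-iodo-4-methoxybenzene
Product: 27 (ArB)(2,4,6-trimethylphenyl)iodonium trifluoromethanesulfonate, via iodonium tosylate 26 (not isolated)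
Conditions: mCPBA, TsOH·H2O, mesitylene, CH2Cl2/CF3CH2OH, rt; then aq NaOTf
Reagents that add atoms: mesitylene Cc1cc(C)cc(C)c1; 4-methylbenzenesulfonic acid Cc1ccc(S(=O)(=O)O)cc1 (anion of 26); sodium trifluoromethanesulfonate [Na+].[O-]S(=O)(=O)C(F)(F)F
Why: One-pot diaryliodonium synthesis: the aryl iodide is oxidised to its trivalent iodine tosylate, which substitutes mesitylene, and the anion is then exchanged. The iodine stays on the ring B' carbon chosen in step 18, and the mesityl group is the one that is not transferred later.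

Step 21
Reactants: 20 (4S)-7-(benzyloxy)-4-(ArD)-3,4-dihydro-2H-chromen-2-ol; 27 (ArB)(2,4,6-trimethylphenyl)iodonium trifluoromethanesulfonate
Product: 29 5-(benzyloxy)-2-[(1S,2R)-2-(ArB)-1-(ArD)-3-hydroxypropyl]phenol, via arylated lactol 28 (not isolated)
Conditions: CuBr (10 mol %), (2S,5S)-5-benzyl-2-tert-butyl-3-methylimidazolidin-4-one·Cl3CCO2H (20 mol %), NaHCO3, toluene/Et2O, 23 °C; then NaBH4, MeOH, 0 °C
Reagents that add atoms: none
Why: Organocatalytic α-arylation of an aldehyde with a diaryliodonium salt under copper catalysis: the amine opens lactol 20 to its (E)-enamine, and the aryl–trivalent copper species formed from CuBr and 27 delivers ring B' (the less hindered aryl group of the salt) to C3. The benzyl group of the catalyst shields one enamine face and sets C3 (R), trans to ring D, which is also the more stable arrangement; reduction with NaBH4 in the same flask removes the aldehyde before the α-aryl centre can epimerise.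

Step 22
Reactants: 29 5-(benzyloxy)-2-[(1S,2R)-2-(ArB)-1-(ArD)-3-hydroxypropyl]phenol
Product: 30 (3R,4S)-7-(benzyloxy)-3-(ArB)-4-(ArD)-3,4-dihydro-2H-chromene
Conditions: PPh3, i-PrO2CN=NCO2i-Pr, THF, 0 °C → rt
Reagents that add atoms: none
Why: Intramolecular Mitsunobu etherification of the phenol with the primary alcohol (6-exo-tet), the standard isoflavan ring closure; the reacting carbon is not a stereocentre, so C3 and C4 are untouched.

Step 23
Reactants: 30 (3R,4S)-7-(benzyloxy)-3-(ArB)-4-(ArD)-3,4-dihydro-2H-chromene
Product: 31 (3R,4S)-3-(2,3-dihydroxy-4-methoxyphenyl)-4-{4-hydroxy-2-[(3R)-7-hydroxy-3,4-dihydro-2H-chromen-3-yl]-6-methoxyphenyl}-3,4-dihydro-2H-chromen-7-ol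
Conditions: H2 (1 atm), 10% Pd/C, THF/MeOH, rt; work-up under Ar
Reagents that add atoms: none
Why: Hydrogenolysis of the five benzyl ethers; the aryl methyl ethers and the chroman C–O bonds are inert, and no stereocentre carries a cleavable benzylic C–O bond.

## Compound list

1 | 2-bromo-4-hydroxybenzaldehyde | O=Cc1ccc(O)cc1Br | starting material
2 | 4-(benzyloxy)-2-bromobenzaldehyde | O=Cc1ccc(OCc2ccccc2)cc1Br | intermediate
3 | [4-(benzyloxy)-2-bromophenyl]methanol | OCc1ccc(OCc2ccccc2)cc1Br | intermediate
4 | 4-(benzyloxy)-2-bromo-1-(bromomethyl)benzene | BrCc1ccc(OCc2ccccc2)cc1Br | intermediate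
5 | methyl 2,4-dihydroxy-6-methylbenzoate (methyl orsellinate) | COC(=O)c1c(C)cc(O)cc1O | starting material
6 | methyl 4-(benzyloxy)-2-hydroxy-6-methylbenzoate | COC(=O)c1c(C)cc(OCc2ccccc2)cc1O | intermediate
7 | methyl 4-(benzyloxy)-2-methoxy-6-methylbenzoate | COC(=O)c1c(C)cc(OCc2ccccc2)cc1OC | intermediate
8 | [5-(benzyloxy)-3-methoxy-2-(methoxycarbonyl)phenyl]acetic acid | COC(=O)c1c(CC(=O)O)cc(OCc2ccccc2)cc1OC | intermediate
9 | [5-(benzyloxy)-3-methoxy-2-(methoxycarbonyl)phenyl]acetic pivalic anhydride | COC(=O)c1c(CC(=O)OC(=O)C(C)(C)C)cc(OCc2ccccc2)cc1OC | intermediate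
10 | methyl 4-(benzyloxy)-2-{2-[(4R)-4-benzyl-2-oxo-1,3-oxazolidin-3-yl]-2-oxoethyl}-6-methoxybenzoate | COC(=O)c1c(CC(=O)N2[C@H](Cc3ccccc3)COC2=O)cc(OCc2ccccc2)cc1OC | intermediate
11 | methyl 4-(benzyloxy)-2-{(2R)-1-[(4R)-4-benzyl-2-oxo-1,3-oxazolidin-3-yl]-3-[4-(benzyloxy)-2-bromophenyl]-1-oxopropan-2-yl}-6-methoxybenzoate | COC(=O)c1c([C@@H](Cc2ccc(OCc3ccccc3)cc2Br)C(=O)N2[C@H](Cc3ccccc3)COC2=O)cc(OCc2ccccc2)cc1OC | intermediate
12 | (2R)-3-[4-(benzyloxy)-2-bromophenyl]-2-[5-(benzyloxy)-2-(hydroxymethyl)-3-methoxyphenyl]propan-1-ol | OCc1c([C@@H](Cc2ccc(OCc3ccccc3)cc2Br)CO)cc(OCc2ccccc2)cc1OC | intermediate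
13 | {4-(benzyloxy)-2-[(3R)-7-(benzyloxy)-3,4-dihydro-2H-chromen-3-yl]-6-methoxyphenyl}methanol | OCc1c([C@@H]2COc3cc(OCc4ccccc4)ccc3C2)cc(OCc2ccccc2)cc1OC | intermediate
14 | 4-(benzyloxy)-2-[(3R)-7-(benzyloxy)-3,4-dihydro-2H-chromen-3-yl]-6-methoxybenzaldehyde | O=Cc1c([C@@H]2COc3cc(OCc4ccccc4)ccc3C2)cc(OCc2ccccc2)cc1OC | intermediate
15 | 1-[3-(benzyloxy)phenyl]ethan-1-one | CC(=O)c1cccc(OCc2ccccc2)c1 | starting material
16 | 1-[5-(benzyloxy)-2-bromophenyl]ethan-1-one | CC(=O)c1cc(OCc2ccccc2)ccc1Br | intermediate
17 | (2E)-3-{4-(benzyloxy)-2-[(3R)-7-(benzyloxy)-3,4-dihydro-2H-chromen-3-yl]-6-methoxyphenyl}-1-[5-(benzyloxy)-2-bromophenyl]prop-2-en-1-one | O=C(/C=C/c1c([C@@H]2COc3cc(OCc4ccccc4)ccc3C2)cc(OCc2ccccc2)cc1OC)c1cc(OCc2ccccc2)ccc1Br | intermediate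
18 | (3S)-6-(benzyloxy)-3-{4-(benzyloxy)-2-[(3R)-7-(benzyloxy)-3,4-dihydro-2H-chromen-3-yl]-6-methoxyphenyl}-2,3-dihydro-1H-inden-1-one | O=C1C[C@H](c2c(OC)cc(OCc3ccccc3)cc2[C@@H]2COc3cc(OCc4ccccc4)ccc3C2)c2ccc(OCc3ccccc3)cc21 | intermediate
19 | (4S)-7-(benzyloxy)-4-{4-(benzyloxy)-2-[(3R)-7-(benzyloxy)-3,4-dihydro-2H-chromen-3-yl]-6-methoxyphenyl}-3,4-dihydro-2H-chromen-2-one | O=C1Oc2cc(OCc3ccccc3)ccc2[C@@H](c2c(OC)cc(OCc3ccccc3)cc2[C@@H]2COc3cc(OCc4ccccc4)ccc3C2)C1 | intermediate
20 | (4S)-7-(benzyloxy)-4-{4-(benzyloxy)-2-[(3R)-7-(benzyloxy)-3,4-dihydro-2H-chromen-3-yl]-6-methoxyphenyl}-3,4-dihydro-2H-chromen-2-ol (both C2 epimers) | OC1Oc2cc(OCc3ccccc3)ccc2[C@@H](c2c(OC)cc(OCc3ccccc3)cc2[C@@H]2COc3cc(OCc4ccccc4)ccc3C2)C1 | intermediate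
21 | 3-methoxybenzene-1,2-diol (3-methoxycatechol) | COc1cccc(O)c1O | starting material
22 | 3-methoxy-1,2-phenylene diacetate | COc1cccc(OC(C)=O)c1OC(C)=O | intermediate
23 | 3-iodo-6-methoxy-1,2-phenylene diacetate | COc1ccc(I)c(OC(C)=O)c1OC(C)=O | intermediate
24 | 3-iodo-6-methoxybenzene-1,2-diol | COc1ccc(I)c(O)c1O | intermediate
25 | 2,3-bis(benzyloxy)-1-iodo-4-methoxybenzene | COc1ccc(I)c(OCc2ccccc2)c1OCc1ccccc1 | intermediate
26 | [2,3-bis(benzyloxy)-4-methoxyphenyl](2,4,6-trimethylphenyl)iodonium 4-methylbenzenesulfonate | COc1ccc([I+]c2c(C)cc(C)cc2C)c(OCc2ccccc2)c1OCc1ccccc1.Cc1ccc(S(=O)(=O)[O-])cc1 | intermediate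
27 | [2,3-bis(benzyloxy)-4-methoxyphenyl](2,4,6-trimethylphenyl)iodonium trifluoromethanesulfonate | COc1ccc([I+]c2c(C)cc(C)cc2C)c(OCc2ccccc2)c1OCc1ccccc1.[O-]S(=O)(=O)C(F)(F)F | intermediate
28 | (3R,4S)-7-(benzyloxy)-3-[2,3-bis(benzyloxy)-4-methoxyphenyl]-4-{4-(benzyloxy)-2-[(3R)-7-(benzyloxy)-3,4-dihydro-2H-chromen-3-yl]-6-methoxyphenyl}-3,4-dihydro-2H-chromen-2-ol (both C2 epimers) | COc1ccc([C@@H]2C(O)Oc3cc(OCc4ccccc4)ccc3[C@H]2c2c(OC)cc(OCc3ccccc3)cc2[C@@H]2COc3cc(OCc4ccccc4)ccc3C2)c(OCc2ccccc2)c1OCc1ccccc1 | intermediate
29 | 5-(benzyloxy)-2-[(1S,2R)-2-[2,3-bis(benzyloxy)-4-methoxyphenyl]-1-{4-(benzyloxy)-2-[(3R)-7-(benzyloxy)-3,4-dihydro-2H-chromen-3-yl]-6-methoxyphenyl}-3-hydroxypropyl]phenol | COc1ccc([C@H](CO)[C@@H](c2ccc(OCc3ccccc3)cc2O)c2c(OC)cc(OCc3ccccc3)cc2[C@@H]2COc3cc(OCc4ccccc4)ccc3C2)c(OCc2ccccc2)c1OCc1ccccc1 | intermediate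
30 | (3R,4S)-7-(benzyloxy)-3-[2,3-bis(benzyloxy)-4-methoxyphenyl]-4-{4-(benzyloxy)-2-[(3R)-7-(benzyloxy)-3,4-dihydro-2H-chromen-3-yl]-6-methoxyphenyl}-3,4-dihydro-2H-chromene | COc1ccc([C@@H]2COc3cc(OCc4ccccc4)ccc3[C@H]2c2c(OC)cc(OCc3ccccc3)cc2[C@@H]2COc3cc(OCc4ccccc4)ccc3C2)c(OCc2ccccc2)c1OCc1ccccc1 | intermediate
31 | (3R,4S)-3-(2,3-dihydroxy-4-methoxyphenyl)-4-{4-hydroxy-2-[(3R)-7-hydroxy-3,4-dihydro-2H-chromen-3-yl]-6-methoxyphenyl}-3,4-dihydro-2H-chromen-7-ol | COc1ccc([C@@H]2COc3cc(O)ccc3[C@H]2c2c(OC)cc(O)cc2[C@@H]2COc3cc(O)ccc3C2)c(O)c1O | target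

## Step count and least certain steps

Total: 23 steps. Longest linear sequence: 15 steps (5 to 31 through steps 4–11, 13–16 and 21–23). Precursor 18 is reached after ten steps of this sequence.

**Step 15 (key step).** The most likely failure is slow addition of the peracid to the conjugated aryl ketone, whose migrating carbon has only a meta-alkoxy group. Long exposure then allows electrophilic hydroxylation of rings D and A'', and any build-up of acid allows competing methylene migration or opening of the aryl lactone.
Fallback, from aldehyde 14 back to lactone 19: the ring A oxygen is brought in with the nucleophile instead of by insertion. 3-(Benzyloxy)phenol is iodinated ortho to the hydroxyl group (I2, NaHCO3) to 5-(benzyloxy)-2-iodophenol F1. F1 is protected as 4-(benzyloxy)-1-iodo-2-(methoxymethoxy)benzene F2. Iodine–magnesium exchange (i-PrMgCl·LiCl) and borylation with B(OMe)3 give [4-(benzyloxy)-2-(methoxymethoxy)phenyl]boronic acid F3. Aldehyde 14 is olefinated with methyl (triphenylphosphoranylidene)acetate to methyl (2E)-3-(ArD)prop-2-enoate F4. Conjugate addition of F3 with [Rh(cod)Cl]2, (R)-BINAP and aqueous KOH in dioxane gives methyl (3S)-3-[4-(benzyloxy)-2-(methoxymethoxy)phenyl]-3-(ArD)propanoate F5. HCl in MeOH removes the acetal and the free phenol lactonises (TsOH cat., toluene) to 19. This path is not the first choice because the ortho-oxygenated boronic acid must be made and is prone to protodeboronation at a hindered acceptor.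

**Step 14.** Carbopalladation at the β-carbon, which is flanked by both ortho substituents of ring D, may be slow. The aryl–palladium intermediate is then reduced to the debrominated chalcone, or the enone is simply reduced. Facial selectivity may also be low on this unusually hindered substrate.
Fallback, from ketone 16 (with aldehyde 14) back to indanone 18: the ring is closed by rhodium-catalysed conjugate addition of an arylboron group. Ketone 16 is borylated (bis(pinacolato)diboron, Pd(dppf)Cl2, KOAc, dioxane) to 1-[5-(benzyloxy)-2-(4,4,5,5-tetramethyl-1,3,2-dioxaborolan-2-yl)phenyl]ethan-1-one F6. Condensation with 14 gives (2E)-3-(ArD)-1-[5-(benzyloxy)-2-(4,4,5,5-tetramethyl-1,3,2-dioxaborolan-2-yl)phenyl]prop-2-en-1-one F7. F7 is cyclised with [Rh(C2H4)2Cl]2, a chiral phosphoramidite ligand and aqueous K3PO4 in toluene to 18; no hydride source is present in this closure.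

**Step 21.** The open form of lactol 20 has a free phenol that can be O-arylated by the copper–aryl species. Enamine formation next to the diarylmethine may be sluggish. The facial preference of the catalyst may oppose that of the substrate.
Fallback, from lactone 19 back to diol 29: the aryl group is put on at the lactone level, where no hydroxyl group is free. Lactone 19 is converted with LiN(SiMe3)2 and Me3SiCl at −78 °C into the silyl ketene acetal {[(4S)-7-(benzyloxy)-4-(ArD)-4H-chromen-2-yl]oxy}trimethylsilane F8. Copper-catalysed arylation with 27 (Cu(OTf)2, 2,6-di-tert-butylpyridine, CH2Cl2) takes place anti to ring D and gives (3R,4S)-7-(benzyloxy)-3-(ArB)-4-(ArD)-3,4-dihydro-2H-chromen-2-one F9. LiAlH4 opens F9 to 29.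

**Step 20.** The very electron-rich iodoarene may be over-oxidised, or its trivalent iodine form may attack a second molecule of 25 instead of mesitylene.
Fallback, from iodide 25 back to tosylate 26 and so to 27: iodine–magnesium exchange (i-PrMgCl·LiCl) and quenching with Bu3SnCl give (ArB)tributylstannane F10. F10 reacts at tin with preformed [hydroxy(tosyloxy)iodo]mesitylene in CH2Cl2 to give 26, so the oxidant never meets ring B'.

## Further compounds

F1 | step 15 | 5-(benzyloxy)-2-iodophenol | Oc1cc(OCc2ccccc2)ccc1I
F2 | step 15 | 4-(benzyloxy)-1-iodo-2-(methoxymethoxy)benzene | COCOc1cc(OCc2ccccc2)ccc1I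
F3 | step 15 | [4-(benzyloxy)-2-(methoxymethoxy)phenyl]boronic acid | COCOc1cc(OCc2ccccc2)ccc1B(O)O
F4 | step 15 | methyl (2E)-3-{4-(benzyloxy)-2-[(3R)-7-(benzyloxy)-3,4-dihydro-2H-chromen-3-yl]-6-methoxyphenyl}prop-2-enoate | COC(=O)/C=C/c1c([C@@H]2COc3cc(OCc4ccccc4)ccc3C2)cc(OCc2ccccc2)cc1OC
F5 | step 15 | methyl (3S)-3-[4-(benzyloxy)-2-(methoxymethoxy)phenyl]-3-{4-(benzyloxy)-2-[(3R)-7-(benzyloxy)-3,4-dihydro-2H-chromen-3-yl]-6-methoxyphenyl}propanoate | COC(=O)C[C@@H](c1ccc(OCc2ccccc2)cc1OCOC)c1c(OC)cc(OCc2ccccc2)cc1[C@@H]1COc2cc(OCc3ccccc3)ccc2C1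
F6 | step 14 | 1-[5-(benzyloxy)-2-(4,4,5,5-tetramethyl-1,3,2-dioxaborolan-2-yl)phenyl]ethan-1-one | CC(=O)c1cc(OCc2ccccc2)ccc1B1OC(C)(C)C(C)(C)O1
F7 | step 14 | (2E)-3-{4-(benzyloxy)-2-[(3R)-7-(benzyloxy)-3,4-dihydro-2H-chromen-3-yl]-6-methoxyphenyl}-1-[5-(benzyloxy)-2-(4,4,5,5-tetramethyl-1,3,2-dioxaborolan-2-yl)phenyl]prop-2-en-1-one | O=C(/C=C/c1c([C@@H]2COc3cc(OCc4ccccc4)ccc3C2)cc(OCc2ccccc2)cc1OC)c1cc(OCc2ccccc2)ccc1B1OC(C)(C)C(C)(C)O1
F8 | step 21 | {[(4S)-7-(benzyloxy)-4-{4-(benzyloxy)-2-[(3R)-7-(benzyloxy)-3,4-dihydro-2H-chromen-3-yl]-6-methoxyphenyl}-4H-chromen-2-yl]oxy}trimethylsilane | C[Si](C)(C)OC1=C[C@H](c2c(OC)cc(OCc3ccccc3)cc2[C@@H]2COc3cc(OCc4ccccc4)ccc3C2)c2ccc(OCc3ccccc3)cc2O1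
F9 | step 21 | (3R,4S)-7-(benzyloxy)-3-[2,3-bis(benzyloxy)-4-methoxyphenyl]-4-{4-(benzyloxy)-2-[(3R)-7-(benzyloxy)-3,4-dihydro-2H-chromen-3-yl]-6-methoxyphenyl}-3,4-dihydro-2H-chromen-2-one | COc1ccc([C@@H]2C(=O)Oc3cc(OCc4ccccc4)ccc3[C@H]2c2c(OC)cc(OCc3ccccc3)cc2[C@@H]2COc3cc(OCc4ccccc4)ccc3C2)c(OCc2ccccc2)c1OCc1ccccc1
F10 | step 20 | [2,3-bis(benzyloxy)-4-methoxyphenyl]tributylstannane | CCCC[Sn](CCCC)(CCCC)c1ccc(OC)c(OCc2ccccc2)c1OCc1ccccc1
A1 | alternative 1 | secondary pinacol boronic ester at C3'' carrying the ring A'' benzyl group (product of the conjunctive coupling) | COc1ccc([C@@H]2COc3cc(OCc4ccccc4)ccc3[C@H]2c2c(OC)cc(OCc3ccccc3)cc2[C@@H](Cc2ccc(OCc3ccccc3)cc2OCOC)B2OC(C)(C)C(C)(C)O2)c(OCc2ccccc2)c1OCc1ccccc1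
A2 | alternative 1 | upper-fragment aryl bromide with bromine at Cf | COc1ccc([C@@H]2COc3cc(OCc4ccccc4)ccc3[C@H]2c2c(OC)cc(OCc3ccccc3)cc2Br)c(OCc2ccccc2)c1OCc1ccccc1
A3 | alternative 1 | 2-ethenyl-4,4,5,5-tetramethyl-1,3,2-dioxaborolane | C=CB1OC(C)(C)C(C)(C)O1
A4 | alternative 1 | 4-(benzyloxy)-2-(methoxymethoxy)phenyl trifluoromethanesulfonate | COCOc1cc(OCc2ccccc2)ccc1OS(=O)(=O)C(F)(F)F
A5 | alternative 2 | tetrabenzyl ether of the target with the ring D hydroxyl free (product of the benzannulation) | COc1ccc([C@@H]2COc3cc(OCc4ccccc4)ccc3[C@H]2c2c(OC)cc(O)cc2[C@@H]2COc3cc(OCc4ccccc4)ccc3C2)c(OCc2ccccc2)c1OCc1ccccc1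
A6 | alternative 2 | α-diazo enone joining the two chromans | COc1ccc([C@@H]2COc3cc(OCc4ccccc4)ccc3[C@H]2C(=[N+]=[N-])C(=O)C(=C)[C@@H]2COc3cc(OCc4ccccc4)ccc3C2)c(OCc2ccccc2)c1OCc1ccccc1
A7 | alternative 2 | methoxyacetylene | COC#C
A8 | alternative 3 | perbenzylated trans-3,4-diarylchroman-2-ol, identical with 28 (product of the annulation) | COc1ccc([C@@H]2C(O)Oc3cc(OCc4ccccc4)ccc3[C@H]2c2c(OC)cc(OCc3ccccc3)cc2[C@@H]2COc3cc(OCc4ccccc4)ccc3C2)c(OCc2ccccc2)c1OCc1ccccc1
A9 | alternative 3 | ring A/ring D diarylcarbinol | Oc1cc(OCc2ccccc2)ccc1C(O)c1c(OC)cc(OCc2ccccc2)cc1[C@@H]1COc2cc(OCc3ccccc3)ccc2C1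
A10 | alternative 3 | [2,3-bis(benzyloxy)-4-methoxyphenyl]acetaldehyde | COc1ccc(CC=O)c(OCc2ccccc2)c1OCc1ccccc1
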